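The constants used here come from no measurement; the flask was simulated.

The reagent charge exceeds the partner charge by 0.800 of substrate charge, and this spare reagent is the amount followed here.

    substrate + reagent → open intermediate (k1 = 0.0092 /M/s)
    reagent + partner → second intermediate (k2 = 0.37 /M/s)
    open intermediate + second intermediate → target (k3 = 0.085 /M/s)
    substrate ⇌ dormant form (K4 = 19, k4 = 0.0086 /s)

common to all: partner 1.20 equiv; time 30 min
- amber: substrate 0.17 M (fed, over 6.0 min); reagent 2.00 equiv; all else is in the flask from the start; the feed brings no volume worth counting
- blue: substrate 0.17 M; reagent 2.00 equiv (fed, over 6.0 min); all else is in the flask from the start; the feed brings no volume worth counting
- red: substrate 0.17 M; reagent 2.00 equiv; everything together at the start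

1. the best flask by amount of target, in percent of the substrate charged; "all alike" if 1.5 percentage points covers them all (amber / blue / red / all alike)
2. amount of target at the end, in percent of the substrate charged, amber
3. amount of target at the end, in percent of the substrate charged, blue
4. amount of target at the end, in percent of the substrate charged, red

1. Charge for charge, partner takes reagent 48.3 times as fast as substrate does, so the reckoning lets substrate meet the spare reagent alone.

2. The spare-reagent constant is the pseudo-first-order constant of substrate against that spare reagent: 0.0751 /min.

3. Parking, the forward step from substrate to dormant form, runs at 0.516 /min, faster than that, so the reckoning lets a share of 12.7% of fresh substrate react first, the head start, and the rest go dormant.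

4. At the balance of step 4, 5.00% of the free and dormant substrate together stands free, so the leak constant is 0.00375 /min. Over 30 min, the reckoning passes 10.6% of that pool on to open intermediate. Second intermediate captures open intermediate much faster than the leak feeds it, so what leaks is counted as target.

5. Red has the head start and the full leak: 22.0%. Amber has both, with the leak shortened by the mean wait in the feed: 21.1%. In blue, the feed has delivered as much reagent as the partner charge after 3.60 min, later than the half-life of 1.34 min of the forward parking step alone, so the reckoning gives blue no head start and the leak from the end of the feed: 8.61%.

6. Turned round, "all alike" needs red and blue within 1.5 percentage points, but the reckoned gap is 13 points. The reckoned best is red.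

The forecast names red, with 19.5% for amber, 10.5% for blue and 22% for red, holding that “blue is clearly worst because the substrate has gone dormant before free reagent appears”. The reckoning above stands higher on amber and lower on blue.

The simulation gives red as best, with 17.2% for amber, 9.60% for blue and 19.2% for red.

A neighbouring flask is like red but holds 0.10 M of substrate, with the same equivalents. Its spare-reagent constant falls with the concentration to 0.0442 /min, so its head start is 7.88%. With the leak over the same time, the reckoning gives 13.8% of its substrate charge as target. At 30.0 min that flask holds 13.0% of its substrate charge as target.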